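Germacrane numbering is used (carbocycle C1–C10; lactone O–C6, C7, C11, C12; C14 = ester carbon on C10). Everything rests on disconnecting the C1=C10 double bond of the ten-membered ring. The key step exploits that this olefin is ring-cis, carries the C14 ester and adjoins the C9 carbinol: C9–C10(=CH2)–C14 is a Morita–Baylis–Hillman acrylate, so ring-closing metathesis of its methylene with a terminal C1 vinyl group closes the carbocycle last and sets the olefin geometry in one operation. The precursor is a seco-diene: a preformed trans-fused α-methylene-γ-butyrolactone bearing the (E)-dienyl chain on C6 and the acrylate arm on C7, assembled by a zinc Barbier coupling.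

Key step: step 10

Convention: 8α means the C8–O bond lies on the same ring face as H7 and the C9 acetate; 8β (target) means the face of the C7–C11 bond.

Assumption: with 2,2-dimethoxyacetaldehyde, β-isocupreidine is taken to select the same aldehyde face as with simple aldehydes, which here carries the descriptor (S); were the opposite sense found, the pseudo-enantiomeric catalyst would be used.

**Step 1**
Reactants: 1 hex-1-en-5-yne; 2 acrolein
Product: 5 rac-(4E)-5-methylnona-1,4,8-trien-3-ol, via alkenylalane 3 (not isolated), via lithium alanate 4 (not isolated)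
Conditions: AlMe3, Cp2ZrCl2 (cat.), CH2Cl2, 0 °C → rt; then MeLi, THF, −78 °C; 2, −78 → 0 °C; aq. Rochelle salt
Reagents that add atoms: trimethylaluminium, C[Al](C)C
Why: Zirconium-catalysed Negishi carboalumination adds Me–Al syn across the terminal alkyne only (the terminal alkene is inert under these conditions), which fixes the E-trisubstituted C4=C5 olefin, and the derived alanate transfers its alkenyl group 1,2 to acrolein; the C6 carbinol is formed racemic.

**Step 2**
Reactants: 5 rac-(4E)-5-methylnona-1,4,8-trien-3-ol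
Product: 6 (3S,4E)-5-methylnona-1,4,8-trien-3-ol
Conditions: immobilised lipase PS (Burkholderia cepacia), vinyl acetate, MTBE, 30 °C, run past half conversion; chromatography
Reagents that add atoms: none
Why: Lipase-catalysed kinetic resolution by transesterification: by the Kazlauskas rule (large = 2-methylalkenyl, medium = vinyl) the (R)-alcohol should be acetylated faster, so the (S)-alcohol, which carries the C6 configuration, is recovered.

**Step 3**
Reactants: 6 (3S,4E)-5-methylnona-1,4,8-trien-3-ol; 7 2-(bromomethyl)prop-2-enoic acid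
Product: 8 (3S,4E)-5-methylnona-1,4,8-trien-3-yl 2-(bromomethyl)prop-2-enoate
Conditions: DIC, DMAP (5 mol%), CH2Cl2, −20 → 0 °C
Reagents that add atoms: none
Why: Steglich esterification acylates the secondary alcohol without breaking its C–O bond (retention at C6), and low temperature with only catalytic DMAP keeps SN2′ attack on the allylic bromide slow.

**Step 4**
Reactants: 8 (3S,4E)-5-methylnona-1,4,8-trien-3-yl 2-(bromomethyl)prop-2-enoate
Product: 9 (5R)-3-(bromomethyl)-5-[(1E)-2-methylhexa-1,5-dien-1-yl]furan-2(5H)-one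
Conditions: Grubbs II (5 mol%), CH2Cl2 (2 mM), 40 °C
Reagents that add atoms: none
Why: Ring-closing metathesis between the C7 vinyl group and the 1,1-disubstituted acrylate closes the butenolide (the lactone ring) with loss of ethylene; the remote C1 vinyl group can reach no unstrained ring and at high dilution should only homodimerise reversibly, and C6 is not touched.

**Step 5**
Reactants: 10 1,1,1,3,3,3-hexafluoropropan-2-yl prop-2-enoate; 11 2,2-dimethoxyacetaldehyde (dried)
Product: 12 1,1,1,3,3,3-hexafluoropropan-2-yl (3S)-3-hydroxy-4,4-dimethoxy-2-methylidenebutanoate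
Conditions: β-isocupreidine (10 mol%), DMF, −55 °C; chromatography
Reagents that add atoms: none
Why: Enantioselective Morita–Baylis–Hillman reaction: the quinuclidine nitrogen adds to the activated acrylate and the catalyst's phenolic OH hydrogen-bonds one diastereomeric aldolate so that only it eliminates quickly, which sets C9 as (S) (see assumption); the adduct is separated from any dioxanone by-product.

**Step 6**
Reactants: 12 1,1,1,3,3,3-hexafluoropropan-2-yl (3S)-3-hydroxy-4,4-dimethoxy-2-methylidenebutanoate
Product: 13 methyl (3S)-3-hydroxy-4,4-dimethoxy-2-methylidenebutanoate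
Conditions: MeOH, Et3N, rt
Reagents that add atoms: methanol, CO
Why: Base-mediated transesterification of the activated hexafluoroisopropyl ester gives the C14 methyl ester without touching C9.

**Step 7**
Reactants: 13 methyl (3S)-3-hydroxy-4,4-dimethoxy-2-methylidenebutanoate
Product: 14 methyl (3S)-3-(acetyloxy)-4,4-dimethoxy-2-methylidenebutanoate
Conditions: AcCl, pyridine, CH2Cl2, 0 °C
Reagents that add atoms: acetyl chloride, CC(Cl)=O
Why: O-Acylation installs the C9 acetate of the target with retention, and pyridine, unlike DABCO-type amines, should not displace the Baylis–Hillman acetate by SN2′.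

**Step 8**
Reactants: 14 methyl (3S)-3-(acetyloxy)-4,4-dimethoxy-2-methylidenebutanoate
Product: 15 methyl (3S)-3-(acetyloxy)-2-methylidene-4-oxobutanoate
Conditions: TFA/H2O (9:1), CH2Cl2, 0 °C; used crude at once
Reagents that add atoms: water, O
Why: Acid-catalysed acetal hydrolysis unmasks the C8 aldehyde under non-basic conditions, so C9 (α to the aldehyde and allylic) should not enolise and the acetate should not migrate.

**Step 9**
Reactants: 9 (5R)-3-(bromomethyl)-5-[(1E)-2-methylhexa-1,5-dien-1-yl]furan-2(5H)-one; 15 methyl (3S)-3-(acetyloxy)-2-methylidene-4-oxobutanoate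
Product: 17 methyl (3S,4R)-3-(acetyloxy)-4-hydroxy-2-methylidene-4-{(2R,3R)-2-[(1E)-2-methylhexa-1,5-dien-1-yl]-4-methylidene-5-oxooxolan-3-yl}butanoate, via allylzinc bromide 16 (not isolated)
Conditions: Zn dust, THF/sat. aq. NH4Cl, 0 °C → rt
Reagents that add atoms: none
Why: Barbier allylation: zinc inserts into the allylic bromide and the 2-(alkoxycarbonyl)allylzinc adds through its γ-carbon C7 (SE2′), which creates the exocyclic C11=C13 methylene; C7 is set trans to the C6 chain (attack anti to it), and C8 by a chair transition state of the ring-locked E-type allylmetal (anti) reinforced by Felkin–Anh addition anti to the C9 acetate, so the 8α (8R) alcohol is expected, the epimer that step 13 inverts.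

**Step 10**
Reactants: 17 methyl (3S,4R)-3-(acetyloxy)-4-hydroxy-2-methylidene-4-{(2R,3R)-2-[(1E)-2-methylhexa-1,5-dien-1-yl]-4-methylidene-5-oxooxolan-3-yl}butanoate
Product: 18 methyl (3aR,4R,5S,6E,10E,11aR)-5-(acetyloxy)-4-hydroxy-10-methyl-3-methylidene-2-oxo-2,3,3a,4,5,8,9,11a-octahydrocyclodeca[b]furan-6-carboxylate
Conditions: Hoveyda–Grubbs II (15 mol%, in portions), 1,4-benzoquinone (cat.), toluene (1 mM), 80 °C, argon sparge
Reagents that add atoms: none
Why: Ring-closing olefin metathesis: the ruthenium carbene loads on the only monosubstituted olefin (the C1 vinyl group), undergoes intramolecular [2+2] cycloaddition with the C10 methylene of the acrylate and cycloreverts with loss of ethylene, closing the ten-membered carbocycle at C1=C10. The closest known reaction types are RCM of Baylis–Hillman-derived 2-substituted acrylates to cyclic enoates and RCM closure of ten-membered germacranolide rings in the presence of an α-methylene lactone. The ring closes by direct macrocyclising metathesis of a diene whose two arms sit on adjacent carbons (C6 and C7) of the trans-fused lactone, which brings the termini together. No stereocentre is formed; the geometric element (C2 cis to C9, ester trans to C2) is controlled by the ring, because a ten-membered ring that already holds the E C4=C5 bond should accept the new trisubstituted olefin only ring-cis, which is also the thermodynamically preferred E-enoate. The step needs site selectivity among five olefins and ring closure over oligomerisation: the trisubstituted C4=C5 bond is inert, closure onto the lactone methylene would give a trans-cyclooctene, and high dilution with portionwise catalyst favours the intramolecular path.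

**Step 11**
Reactants: 19 methyl 2-(hydroxymethyl)prop-2-enoate
Product: 20 methyl 2-({[tert-butyl(dimethyl)silyl]oxy}methyl)prop-2-enoate
Conditions: TBSCl, imidazole, CH2Cl2, 0 °C → rt
Reagents that add atoms: tert-butyldimethylsilyl chloride, CC(C)(C)[Si](C)(C)Cl
Why: Silylation of the primary allylic alcohol masks it so that the acid can later act only as a carboxylate nucleophile.

**Step 12**
Reactants: 20 methyl 2-({[tert-butyl(dimethyl)silyl]oxy}methyl)prop-2-enoate
Product: 21 2-({[tert-butyl(dimethyl)silyl]oxy}methyl)prop-2-enoic acid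
Conditions: LiOH, THF/H2O, 0 °C; then 1 M HCl to pH 4
Reagents that add atoms: lithium hydroxide, [Li+].[OH-]
Why: Saponification of the methyl ester under cold, dilute conditions should leave the primary TBS ether intact.

**Step 13**
Reactants: 18 methyl (3aR,4R,5S,6E,10E,11aR)-5-(acetyloxy)-4-hydroxy-10-methyl-3-methylidene-2-oxo-2,3,3a,4,5,8,9,11a-octahydrocyclodeca[b]furan-6-carboxylate; 21 2-({[tert-butyl(dimethyl)silyl]oxy}methyl)prop-2-enoic acid
Product: 22 methyl (3aS,4S,5S,6E,10E,11aR)-5-(acetyloxy)-4-{[2-({[tert-butyl(dimethyl)silyl]oxy}methyl)prop-2-enoyl]oxy}-10-methyl-3-methylidene-2-oxo-2,3,3a,4,5,8,9,11a-octahydrocyclodeca[b]furan-6-carboxylate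
Conditions: PPh3, DIAD (betaine pre-formed), toluene, 0 °C → rt
Reagents that add atoms: none
Why: Mitsunobu esterification: the 8α-alcohol is activated as its oxyphosphonium ion and displaced by the carboxylate with inversion (SN2), which installs the C8 acyl group and corrects C8 to 8β (8S) in one operation; pre-forming the betaine keeps free phosphine away from the Michael acceptors.

**Step 14**
Reactants: 22 methyl (3aS,4S,5S,6E,10E,11aR)-5-(acetyloxy)-4-{[2-({[tert-butyl(dimethyl)silyl]oxy}methyl)prop-2-enoyl]oxy}-10-methyl-3-methylidene-2-oxo-2,3,3a,4,5,8,9,11a-octahydrocyclodeca[b]furan-6-carboxylate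
Product: 23 methyl (3aS,4S,5S,6E,10E,11aR)-5-(acetyloxy)-4-{[2-(hydroxymethyl)prop-2-enoyl]oxy}-10-methyl-3-methylidene-2-oxo-2,3,3a,4,5,8,9,11a-octahydrocyclodeca[b]furan-6-carboxylate (target, CNP0291058.1)
Conditions: HF·pyridine, THF/pyridine, 0 °C
Reagents that add atoms: none
Why: Buffered fluoride desilylation cleaves the primary TBS ether and should leave the acetate, both acrylate esters and the α-methylene lactone untouched; no stereocentre is affected.

**Compound list**

1 | hex-1-en-5-yne | C=CCCC#C | starting material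
2 | acrolein (prop-2-enal) | C=CC=O | starting material
3 | [(1E)-2-methylhexa-1,5-dien-1-yl]dimethylalumane (formed in situ) | C=CCC/C(C)=C/[Al](C)C | intermediate
4 | lithium trimethyl[(1E)-2-methylhexa-1,5-dien-1-yl]aluminate (formed in situ) | [Li+].C=CCC/C(C)=C/[Al-](C)(C)C | intermediate
5 | rac-(4E)-5-methylnona-1,4,8-trien-3-ol | C=CCC/C(C)=C/C(O)C=C | intermediate
6 | (3S,4E)-5-methylnona-1,4,8-trien-3-ol | C=CCC/C(C)=C/[C@@H](O)C=C | intermediate
7 | 2-(bromomethyl)prop-2-enoic acid | C=C(CBr)C(=O)O | starting material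
8 | (3S,4E)-5-methylnona-1,4,8-trien-3-yl 2-(bromomethyl)prop-2-enoate | C=CCC/C(C)=C/[C@@H](OC(=O)C(=C)CBr)C=C | intermediate
9 | (5R)-3-(bromomethyl)-5-[(1E)-2-methylhexa-1,5-dien-1-yl]furan-2(5H)-one | C=CCC/C(C)=C/[C@H]1OC(=O)C(CBr)=C1 | intermediate
10 | 1,1,1,3,3,3-hexafluoropropan-2-yl prop-2-enoate | C=CC(=O)OC(C(F)(F)F)C(F)(F)F | starting material
11 | 2,2-dimethoxyacetaldehyde | COC(OC)C=O | starting material
12 | 1,1,1,3,3,3-hexafluoropropan-2-yl (3S)-3-hydroxy-4,4-dimethoxy-2-methylidenebutanoate | COC(OC)[C@@H](O)C(=C)C(=O)OC(C(F)(F)F)C(F)(F)F | intermediate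
13 | methyl (3S)-3-hydroxy-4,4-dimethoxy-2-methylidenebutanoate | COC(OC)[C@@H](O)C(=C)C(=O)OC | intermediate
14 | methyl (3S)-3-(acetyloxy)-4,4-dimethoxy-2-methylidenebutanoate | COC(OC)[C@@H](OC(C)=O)C(=C)C(=O)OC | intermediate
15 | methyl (3S)-3-(acetyloxy)-2-methylidene-4-oxobutanoate | O=C[C@@H](OC(C)=O)C(=C)C(=O)OC | intermediate
16 | bromo{[(5R)-5-[(1E)-2-methylhexa-1,5-dien-1-yl]-2-oxo-2,5-dihydrofuran-3-yl]methyl}zinc (formed in situ) | C=CCC/C(C)=C/[C@H]1OC(=O)C(C[Zn]Br)=C1 | intermediate
17 | methyl (3S,4R)-3-(acetyloxy)-4-hydroxy-2-methylidene-4-{(2R,3R)-2-[(1E)-2-methylhexa-1,5-dien-1-yl]-4-methylidene-5-oxooxolan-3-yl}butanoate | O[C@H]([C@H]1C(=C)C(=O)O[C@@H]1/C=C(\C)CCC=C)[C@@H](OC(C)=O)C(=C)C(=O)OC | intermediate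
18 | methyl (3aR,4R,5S,6E,10E,11aR)-5-(acetyloxy)-4-hydroxy-10-methyl-3-methylidene-2-oxo-2,3,3a,4,5,8,9,11a-octahydrocyclodeca[b]furan-6-carboxylate (8α-alcohol) | O[C@@H]1[C@H]2C(=C)C(=O)O[C@@H]2/C=C(\C)CC/C=C(/C(=O)OC)[C@@H]1OC(C)=O | intermediate
19 | methyl 2-(hydroxymethyl)prop-2-enoate | C=C(CO)C(=O)OC | starting material
20 | methyl 2-({[tert-butyl(dimethyl)silyl]oxy}methyl)prop-2-enoate | C=C(CO[Si](C)(C)C(C)(C)C)C(=O)OC | intermediate
21 | 2-({[tert-butyl(dimethyl)silyl]oxy}methyl)prop-2-enoic acid | C=C(CO[Si](C)(C)C(C)(C)C)C(=O)O | intermediate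
22 | methyl (3aS,4S,5S,6E,10E,11aR)-5-(acetyloxy)-4-{[2-({[tert-butyl(dimethyl)silyl]oxy}methyl)prop-2-enoyl]oxy}-10-methyl-3-methylidene-2-oxo-2,3,3a,4,5,8,9,11a-octahydrocyclodeca[b]furan-6-carboxylate | C=C(CO[Si](C)(C)C(C)(C)C)C(=O)O[C@H]1[C@H]2C(=C)C(=O)O[C@@H]2/C=C(\C)CC/C=C(/C(=O)OC)[C@@H]1OC(C)=O | intermediate
23 | methyl (3aS,4S,5S,6E,10E,11aR)-5-(acetyloxy)-4-{[2-(hydroxymethyl)prop-2-enoyl]oxy}-10-methyl-3-methylidene-2-oxo-2,3,3a,4,5,8,9,11a-octahydrocyclodeca[b]furan-6-carboxylate | C=C(CO)C(=O)O[C@H]1[C@H]2C(=C)C(=O)O[C@@H]2/C=C(\C)CC/C=C(/C(=O)OC)[C@@H]1OC(C)=O | target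

**Step count and risks**

Total step count: 14. Longest linear sequence: 8 steps (1, 2, 3, 4, 9, 10, 13, 14).

Steps most likely to fail:

1. Step 10 (ring-closing metathesis). The C1 ruthenium alkylidene may meet a second molecule faster than it reaches the hindered C10 methylene across a strained ten-membered transition state, so that oligomers form and the catalyst decays. The fallback sets out from 9 and 14 and comes back at 18. The C1=C10 bond is made first and intermolecularly, where ring strain plays no part, and the ring is then closed at C7–C8. Cross-metathesis of the terminal olefin of 9 with excess 14 (Hoveyda–Grubbs II, CH2Cl2, 40 °C, concentrated) should give methyl (2E,6E)-2-[(1S)-1-(acetyloxy)-2,2-dimethoxyethyl]-7-[(2R)-4-(bromomethyl)-5-oxo-2,5-dihydrofuran-2-yl]-6-methylhepta-2,6-dienoate F1. Acetal hydrolysis (TFA/H2O) gives methyl (2E,6E)-2-[(1S)-1-(acetyloxy)-2-oxoethyl]-7-[(2R)-4-(bromomethyl)-5-oxo-2,5-dihydrofuran-2-yl]-6-methylhepta-2,6-dienoate F2. An intramolecular Nozaki–Hiyama–Kishi-type allylation (CrCl2, THF/DMF, high dilution) then adds the allylchromium through C7 to the C8 aldehyde, which closes the carbocycle and creates the methylene lactone; the same trans, anti and Felkin preferences as in step 9 should lead to 18.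

2. Step 13 (Mitsunobu inversion). E2 elimination of the oxyphosphonium ion, or participation of the C9 acetate (acetoxonium ion, giving retention or acyl scrambling), may outrun SN2 displacement at the hindered ring carbinol. The fallback sets out from 18 and comes back at 22. Buffered Dess–Martin oxidation gives methyl (3aS,5S,6E,10E,11aR)-5-(acetyloxy)-10-methyl-3-methylidene-2,4-dioxo-2,3,3a,4,5,8,9,11a-octahydrocyclodeca[b]furan-6-carboxylate F3. Luche reduction (NaBH4, CeCl3, MeOH, −78 °C), with hydride expected to add anti to the C9 acetate (Felkin–Anh), should give methyl (3aR,4S,5S,6E,10E,11aR)-5-(acetyloxy)-4-hydroxy-10-methyl-3-methylidene-2-oxo-2,3,3a,4,5,8,9,11a-octahydrocyclodeca[b]furan-6-carboxylate F4. Steglich acylation of this 8β-alcohol with 21 (DIC, DMAP, CH2Cl2), with retention, gives 22.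

3. Step 9 (Barbier coupling). The α-acetoxy-β,γ-unsaturated aldehyde may enolise or be reduced in the aqueous zinc/ammonium chloride medium, the bromide may be reduced or homocoupled before addition, or the new C8 hydroxyl may lactonise onto the C14 ester. The fallback sets out from 9 and comes back at 17. Palladium-catalysed borylation of 9 (B2pin2, Pd2(dba)3, toluene/DMSO, rt) gives the isolable allylboronate (5R)-5-[(1E)-2-methylhexa-1,5-dien-1-yl]-3-[(4,4,5,5-tetramethyl-1,3,2-dioxaborolan-2-yl)methyl]furan-2(5H)-one F5. Allylboration of 15 in dry toluene (rt, neutral, closed six-membered transition state with the same trans, anti and Felkin sense) and mild aqueous work-up should give 17.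

Further compounds
F1 | step 10 | methyl (2E,6E)-2-[(1S)-1-(acetyloxy)-2,2-dimethoxyethyl]-7-[(2R)-4-(bromomethyl)-5-oxo-2,5-dihydrofuran-2-yl]-6-methylhepta-2,6-dienoate | COC(OC)[C@@H](OC(C)=O)/C(C(=O)OC)=C\CC/C(C)=C/[C@H]1OC(=O)C(CBr)=C1
F2 | step 10 | methyl (2E,6E)-2-[(1S)-1-(acetyloxy)-2-oxoethyl]-7-[(2R)-4-(bromomethyl)-5-oxo-2,5-dihydrofuran-2-yl]-6-methylhepta-2,6-dienoate | O=C[C@@H](OC(C)=O)/C(C(=O)OC)=C\CC/C(C)=C/[C@H]1OC(=O)C(CBr)=C1
F3 | step 13 | methyl (3aS,5S,6E,10E,11aR)-5-(acetyloxy)-10-methyl-3-methylidene-2,4-dioxo-2,3,3a,4,5,8,9,11a-octahydrocyclodeca[b]furan-6-carboxylate | O=C1[C@H]2C(=C)C(=O)O[C@@H]2/C=C(\C)CC/C=C(/C(=O)OC)[C@@H]1OC(C)=O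
F4 | step 13 | methyl (3aR,4S,5S,6E,10E,11aR)-5-(acetyloxy)-4-hydroxy-10-methyl-3-methylidene-2-oxo-2,3,3a,4,5,8,9,11a-octahydrocyclodeca[b]furan-6-carboxylate | O[C@H]1[C@H]2C(=C)C(=O)O[C@@H]2/C=C(\C)CC/C=C(/C(=O)OC)[C@@H]1OC(C)=O
F5 | step 9 | (5R)-5-[(1E)-2-methylhexa-1,5-dien-1-yl]-3-[(4,4,5,5-tetramethyl-1,3,2-dioxaborolan-2-yl)methyl]furan-2(5H)-one | C=CCC/C(C)=C/[C@H]1OC(=O)C(CB2OC(C)(C)C(C)(C)O2)=C1
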